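The route rests on cutting two C–O bonds of the target: the benzylic C–OAr ether bond and the O4–C3a bond of the tetrahydrofuran (ring B) fused to the γ-lactone (ring A). The feature exploited is that the benzylic carbon and C5–O4 are threo (both S), the outcome of anti opening of a cis-epoxide, and that O4 sits 1,5 to C3a, the β-carbon of a latent butenolide. In one operation the 7-phenoxide of (S)-pinocembrin opens the epoxide at its benzylic carbon and the freed oxygen closes ring B by oxa-Michael addition, setting two stereocentres. The precursor is an (R)-5-substituted butenolide carrying a (2S,3R)-cis-3-phenyloxiranylmethyl group.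

Key step: step 7

Remark: the (R,R)-(salen)MnCl catalyst is assumed to show the facial sense it has with cis-β-methylstyrene (benzylic carbon R), which is the (2S,3R)-oxirane needed; bicycle numbering is O1, C2(=O), C3, C3a, O4, C5, C6, C6a.

Step 1
Reactants: 1 phenylacetylene; 2 (R)-epichlorohydrin
Product: 4 (R)-1-chloro-5-phenylpent-4-yn-2-ol, via lithium phenylacetylide 3 (not isolated)
Conditions: n-BuLi, THF, −78 °C; then BF3·OEt2, 2, −78 °C; aq. NH4Cl
Reagents that add atoms: none
Why: Lewis-acid-promoted SN2 opening of an epoxide by a lithium acetylide: BF3 activates the oxirane so that the acetylide attacks its unsubstituted carbon at −78 °C faster than it displaces chloride, and the C–O stereocentre of 2 is not a reaction site and is carried over as (R).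

Step 2
Reactants: 4 (R)-1-chloro-5-phenylpent-4-yn-2-ol
Product: 5 (2R,4Z)-1-chloro-5-phenylpent-4-en-2-ol
Conditions: H2 (1 atm), Pd/CaCO3 poisoned with Pb(OAc)2 (Lindlar catalyst), quinoline, EtOAc, rt
Reagents that add atoms: none
Why: Lindlar semihydrogenation adds H2 syn on the poisoned palladium surface and stops at the alkene, giving the Z-styrene while the alkyl chloride and the carbinol centre stay untouched.

Step 3
Reactants: 5 (2R,4Z)-1-chloro-5-phenylpent-4-en-2-ol
Product: 7 (3R,5Z)-6-phenylhexa-1,5-dien-3-ol, via (R)-2-[(Z)-cinnamyl]oxirane 6 (not isolated)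
Conditions: Me3S+ I− (4 equiv), n-BuLi (3.9 equiv), THF, −10 °C → rt
Reagents that add atoms: trimethylsulfonium iodide, C[S+](C)C.[I-] (one CH2 carbon, delivered as its ylide)
Why: One-carbon homologation of a terminal epoxide to an allylic alcohol with excess dimethylsulfonium methylide: the ylide first acts as base to close the chlorohydrin to epoxide 6, then opens 6 at its CH2 group, and the sulfonium alkoxide loses Me2S by ylide-mediated syn-elimination, so the carbinol centre keeps its oxygen and its configuration.

Step 4
Reactants: 7 (3R,5Z)-6-phenylhexa-1,5-dien-3-ol; 8 acryloyl chloride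
Product: 9 (3R,5Z)-6-phenylhexa-1,5-dien-3-yl prop-2-enoate
Conditions: Et3N, CH2Cl2, −20 → 0 °C
Reagents that add atoms: none
Why: Base-mediated O-acylation of a secondary alcohol with an acid chloride, run cold to avoid acrylate polymerisation; the stereocentre is not involved.

Step 5
Reactants: 9 (3R,5Z)-6-phenylhexa-1,5-dien-3-yl prop-2-enoate
Product: 10 (2R)-1-[(2S,3R)-3-phenyloxiran-2-yl]but-3-en-2-yl prop-2-enoate
Conditions: (R,R)-(salen)MnCl (5 mol%; salen = N,N'-bis(3,5-di-tert-butylsalicylidene)cyclohexane-1,2-diamine dianion, trivalent manganese), mCPBA, NMO, CH2Cl2, −78 °C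
Reagents that add atoms: mCPBA (3-chloroperoxybenzoic acid), OOC(=O)c1cccc(Cl)c1
Why: Jacobsen–Katsuki epoxidation: the electrophilic oxo-manganese species should react only with the conjugated cis-disubstituted styrene (the acrylate is electron-poor, the allylic-ester vinyl group unactivated), and the (R,R)-ligand directs oxygen to the face that gives the (2S,3R)-cis-oxirane, so both new centres are set by catalyst control and, the substrate being enantiopure, minor isomers are diastereomers removable by chromatography.

Step 6
Reactants: 10 (2R)-1-[(2S,3R)-3-phenyloxiran-2-yl]but-3-en-2-yl prop-2-enoate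
Product: 11 (5R)-5-{[(2S,3R)-3-phenyloxiran-2-yl]methyl}furan-2(5H)-one
Conditions: second-generation Grubbs catalyst [(H2IMes)(PCy3)Cl2Ru=CHPh, 5 mol%], CH2Cl2 (0.005 M), 40 °C
Reagents that add atoms: none
Why: Ring-closing metathesis of the allyl acrylate unit should give the five-membered butenolide with loss of ethylene; the epoxide is inert to the ruthenium carbene and, the styrene having been oxidised beforehand, no other alkene can divert the carbene or lose its geometry.

Step 7
Reactants: 11 (5R)-5-{[(2S,3R)-3-phenyloxiran-2-yl]methyl}furan-2(5H)-one; 12 (S)-pinocembrin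
Product: 14 (3aR,5S,6aR)-5-[(S)-{[(2S)-5-hydroxy-4-oxo-2-phenyl-3,4-dihydro-2H-chromen-7-yl]oxy}(phenyl)methyl]tetrahydrofuro[3,2-b]furan-2(3H)-one (target), via ring-opened hydroxy butenolide 13 (not isolated)
Conditions: 12 (1.3 equiv), Cs2CO3 (0.3 equiv), DMF, 25 → 60 °C, Ar
Reagents that add atoms: none
Why: Proposed new method: the cesium 7-phenoxide of 12 attacks the benzylic oxirane carbon of 11 from the rear (SN2, inversion, giving the S aryl ether 13), and the oxygen released on C5 then adds to the β-carbon of the butenolide, the lactone enolate being protonated by more 12 so that the base turns over. The closest known reactions are the base-mediated phenolysis of aryl epoxides at the benzylic carbon with inversion and the base-catalysed intramolecular oxa-Michael addition of γ-(2-hydroxyalkyl)butenolides to furo[3,2-b]furanones; only their union in one flask is new. Ring B closes by a 5-exo-trig attack of O4 on C3a. The benzylic centre is fixed by the oxirane configuration through inversion and C3a by the existing C6a centre, since the bicyclo[3.3.0] lactone can only be cis-fused, while C5 and C6a are carried over and leave the side chain on the convex face. The step needs benzylic rather than C2 opening, O- rather than C-alkylation and reaction of the 7-OH rather than the 5-OH: phenyl stabilisation of the SN2 transition state and the branched, inductively deactivated C2 favour the benzylic carbon, the cesium phenoxide in DMF favours O-attack, and the 5-OH is tied up in a hydrogen bond to the C4 carbonyl. The phenol-buffered, weakly basic medium should leave the flavanone C2 centre and the γ-hydrogen of the butenolide alone.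

Compound list
1 | phenylacetylene | C#Cc1ccccc1 | starting material
2 | (R)-epichlorohydrin | ClC[C@H]1CO1 | starting material
3 | lithium phenylacetylide | [Li]C#Cc1ccccc1 | intermediate (not isolated)
4 | (R)-1-chloro-5-phenylpent-4-yn-2-ol | ClC[C@H](O)CC#Cc1ccccc1 | intermediate
5 | (2R,4Z)-1-chloro-5-phenylpent-4-en-2-ol | ClC[C@H](O)C/C=C\c1ccccc1 | intermediate
6 | (R)-2-[(2Z)-3-phenylprop-2-en-1-yl]oxirane | C(/C=C\c1ccccc1)[C@@H]1CO1 | intermediate (not isolated)
7 | (3R,5Z)-6-phenylhexa-1,5-dien-3-ol | C=C[C@H](O)C/C=C\c1ccccc1 | intermediate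
8 | acryloyl chloride | C=CC(=O)Cl | starting material
9 | (3R,5Z)-6-phenylhexa-1,5-dien-3-yl prop-2-enoate | C=CC(=O)O[C@@H](C=C)C/C=C\c1ccccc1 | intermediate
10 | (2R)-1-[(2S,3R)-3-phenyloxiran-2-yl]but-3-en-2-yl prop-2-enoate | C=CC(=O)O[C@@H](C=C)C[C@@H]1O[C@@H]1c1ccccc1 | intermediate
11 | (5R)-5-{[(2S,3R)-3-phenyloxiran-2-yl]methyl}furan-2(5H)-one | O=C1C=C[C@@H](C[C@@H]2O[C@@H]2c2ccccc2)O1 | intermediate (key-step precursor)
12 | (S)-pinocembrin | Oc1cc(O)c2c(c1)O[C@H](c1ccccc1)CC2=O | starting material
13 | (5R)-5-[(2S,3S)-2-hydroxy-3-{[(2S)-5-hydroxy-4-oxo-2-phenyl-3,4-dihydro-2H-chromen-7-yl]oxy}-3-phenylpropyl]furan-2(5H)-one | O=C1C=C[C@@H](C[C@H](O)[C@@H](Oc2cc(O)c3c(c2)O[C@H](c2ccccc2)CC3=O)c2ccccc2)O1 | intermediate (not isolated)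
14 | (3aR,5S,6aR)-5-[(S)-{[(2S)-5-hydroxy-4-oxo-2-phenyl-3,4-dihydro-2H-chromen-7-yl]oxy}(phenyl)methyl]tetrahydrofuro[3,2-b]furan-2(3H)-one | O=C1C[C@H]2O[C@H]([C@@H](Oc3cc(O)c4c(c3)O[C@H](c3ccccc3)CC4=O)c3ccccc3)C[C@H]2O1 | target

Total step count: 7. Longest linear sequence: 7 steps (1 and 2 to 14).

Steps most likely to fail

Step 7 (Proposed new method). The 7-phenoxide is a weak, vinylogous-carboxylate-like nucleophile, so epoxide opening may be slow. That leaves time for attack at the non-benzylic oxirane carbon, C-alkylation of the phloroglucinol ring, base-induced epimerisation at the γ-carbon of the butenolide before ring closure, or retro-oxa-Michael opening of the flavanone with loss of its C2 configuration. The fallback uses known chemistry only: it makes the aryl ether on a substrate with no Michael acceptor and then builds both rings by palladium-catalysed oxycarbonylation. It sets out from dienol 7, which is silylated (TBSCl, imidazole, DMF) to the TBS ether F1 and epoxidised under the step 5 conditions to the cis-epoxide F2. Benzylic phenolysis with 12 (Cs2CO3, DMF, 60 °C) should give the hydroxy aryl ether F3, and desilylation (HF·pyridine, THF) the ene-1,3-diol F4. Oxycarbonylation (PdCl2 cat., CuCl2, NaOAc, AcOH, CO 1 atm, rt) then closes ring B by 5-exo oxypalladation and ring A by CO insertion and capture of the acyl-palladium by the allylic hydroxyl, necessarily cis-fused. The fallback rejoins the route at target 14.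

Step 5. Facial discrimination may be incomplete, and the stepwise oxygen transfer may allow bond rotation in the benzylic radical intermediate, leaking material to trans-epoxide. The fallback replaces metal-oxo transfer by concerted, metal-free dioxirane transfer (Shi epoxidation), which cannot scramble alkene geometry. Compound 9 is treated with Oxone and K2CO3 buffer in MeCN–dimethoxymethane–water at 0 °C, with the glucose-derived oxazolidinone ketone of the series that gives the (1R,2S)-oxide from cis-β-methylstyrene. It sets out from 9 and returns at 10; no new compound arises (F0).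

Step 6. Closure to the electron-poor five-membered lactone may be slow, so that catalyst decomposition and intermolecular metathesis outrun ring closure. The fallback builds the butenolide by lactone annulation of a terminal epoxide and sets out from chlorohydrin 5.
- Closure with K2CO3 in MeOH gives epoxide 6, now isolated.
- Opening of 6 at its CH2 group with the dianion of (phenylselanyl)acetic acid (2 LDA, THF, 0 °C) should give the γ-hydroxy-α-selanyl acid F5.
- Lactonisation (TsOH cat., benzene) gives the α-(phenylselanyl) lactone F6.
- Oxidation (H2O2, pyridine, CH2Cl2, 0 °C) with selenoxide syn-elimination gives the (Z)-cinnamyl butenolide F7.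
- Epoxidation of F7 under the step 5 conditions, where the butenolide alkene is inert, returns the route at 11.

Further compounds
F1 | step 7 | tert-butyl(dimethyl){[(3R,5Z)-6-phenylhexa-1,5-dien-3-yl]oxy}silane | C=C[C@H](O[Si](C)(C)C(C)(C)C)C/C=C\c1ccccc1
F2 | step 7 | tert-butyl(dimethyl)({(2R)-1-[(2S,3R)-3-phenyloxiran-2-yl]but-3-en-2-yl}oxy)silane | C=C[C@H](O[Si](C)(C)C(C)(C)C)C[C@@H]1O[C@@H]1c1ccccc1
F3 | step 7 | (2S)-7-{[(1S,2S,4R)-4-{[tert-butyl(dimethyl)silyl]oxy}-2-hydroxy-1-phenylhex-5-en-1-yl]oxy}-5-hydroxy-2-phenyl-2,3-dihydro-4H-chromen-4-one | C=C[C@H](O[Si](C)(C)C(C)(C)C)C[C@H](O)[C@@H](Oc1cc(O)c2c(c1)O[C@H](c1ccccc1)CC2=O)c1ccccc1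
F4 | step 7 | (2S)-7-{[(1S,2S,4R)-2,4-dihydroxy-1-phenylhex-5-en-1-yl]oxy}-5-hydroxy-2-phenyl-2,3-dihydro-4H-chromen-4-one | C=C[C@H](O)C[C@H](O)[C@@H](Oc1cc(O)c2c(c1)O[C@H](c1ccccc1)CC2=O)c1ccccc1
F0 | step 5 | none | none
F5 | step 6 | (4R,6Z)-4-hydroxy-7-phenyl-2-(phenylselanyl)hept-6-enoic acid (C2 epimers) | OC(=O)C([Se]c1ccccc1)C[C@H](O)C/C=C\c1ccccc1
F6 | step 6 | (5R)-5-[(2Z)-3-phenylprop-2-en-1-yl]-3-(phenylselanyl)dihydrofuran-2(3H)-one (C3 epimers) | O=C1C([Se]c2ccccc2)C[C@@H](C/C=C\c2ccccc2)O1
F7 | step 6 | (5R)-5-[(2Z)-3-phenylprop-2-en-1-yl]furan-2(5H)-one | O=C1C=C[C@@H](C/C=C\c2ccccc2)O1
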